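The constants say what each catalyst intermediate does: it loses its substrate again or meets partner.

    partner + catalyst intermediate B → free catalyst + right-handed product (k1 = 2.0 M⁻¹ s⁻¹)
    left-handed product ⇌ right-handed product (k2 = 7.5 × 10⁻⁴ s⁻¹)
    free catalyst + right-handed substrate ⇌ catalyst intermediate B (K3 = 3.6 M⁻¹, k3 = 57 M⁻¹ s⁻¹)
    free catalyst + left-handed substrate ⇌ catalyst intermediate A (K4 = 19 M⁻¹, k4 = 10 M⁻¹ s⁻¹)
    partner + catalyst intermediate A → free catalyst + left-handed product (k5 = 21 M⁻¹ s⁻¹)

left-handed substrate 0.10 M; partner 0.0800 M (in portions, 4); free catalyst 0.38 mM; right-handed substrate 0.10 M; time 40 h; the portions of partner follow each other after 5.0 min, the first at the start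

- free catalyst is single-handed; left-handed substrate and right-handed substrate are mirror images of each other, charged as a racemate, each of them at the stated concentration
- run time (flask): 40 h

* the left-handed product standing at 40 h, as a percentage of the left-handed substrate and right-handed substrate together charged
* the right-handed substrate standing at 40 h, as a percentage of the left-handed substrate and right-handed substrate together charged

Partner is the limiting reagent, at 0.0800 M against 0.200 M of substrates, and each partner makes one product. In this flask the two products relax into each other with half-life 0.128 h, far shorter than 40 h, so I expected 20.0 % of left-handed product.

For the right-handed substrate I used the selectivity factor s, how many times faster left-handed substrate is consumed than right-handed, each per unit of its own concentration. Each substrate's rate constant is its binding rate constant times the share of its intermediate that goes on to product. Catalyst intermediate A falls back at 0.526 s⁻¹, catalyst intermediate B at 15.8 s⁻¹. As c(partner) falls, s climbs to its ceiling, 55.4, the ratio of the products of turnover and equilibrium constants.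

With s held constant, ln(fraction of left-handed substrate left) over ln(fraction of right-handed substrate left) equals s, and the two fractions sum to 1.20 here. So s at its ceiling gave the bound from above, 48.7 % of the charges.

For the bound from below I needed the peak of c(partner). Late in the additions, I reckoned 0.106 mM in catalyst intermediate A, so partner's half-life was 5.17 min, about the interval of 5.0 min. Half of it stands over each time, so the peak stays near two portions, 40.0 mM. There s is 21.5, giving 46.9 %. I committed to the middle, 47.8 %.

The forecast gave 20 % and 47.9 %, between 47.7 % and 48.1 %, with a selectivity factor that “runs from about 24 to 55”. Its right-handed figure lies below my upper bound and above my lower one.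

The flask gave 20.0 % and 47.9 %, with 0 % of its partner left at 40.0 h. Its 24 % and 96 % of the substrates' own charges read as a selectivity factor near 33.4, below the ceiling 55.4. In the neighbour flask with 0.020 M of partner, that ceiling put 99.6 % of the right-handed charge left, and s at two portions, 39.7, put 99.4 %. The neighbour flask kept 99.5 %.

The constants are assumed; the flask was simulated.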